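**Assumptions (one line):** (S)-terpinen-4-ol is available as a single enantiomer (tea-tree-oil constituent). The Cope closure in Step 8 and the hydride and protonation facial preferences in Steps 9 and 10 follow the stated substrate-control arguments.

## Retrosynthetic overview
1. Ferutinine ⇐ Mitsunobu p-hydroxybenzoylation, with inversion, of the C6 alcohol ⇐ C6 ketone ⇐ silyl enol ether.
2. The seven-membered ring and the quaternary C(Me) (C4 in daucane numbering) form in one operation: Rh-vinylcarbenoid cyclopropanation of a 2-siloxydiene, then divinylcyclopropane–cycloheptadiene (Cope) rearrangement, a formal [4+3].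
3. The vinylcarbene comes from methyl vinyl ketone (MVK) tosylhydrazone. The diene comes from a cyclopentenyl methyl ketone.
4. That cyclopentene comes from ozonolysis and aldol condensation of (S)-terpinen-4-ol, which supplies the C(OH)iPr stereocentre.
5. Order of ring formation: five-membered ring first, then the seven-membered ring.

## Route

**Step 1**
Reactants: 1, (S)-terpinen-4-ol
Product: 2, its tert-butyldimethylsilyl (TBS) ether
Conditions: TBSOTf, 2,6-lutidine, CH2Cl2, −78 → 0 °C
Reagents that add atoms: TBSOTf, CC(C)(C)[Si](C)(C)OS(=O)(=O)C(F)(F)F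
Why: Silylation of the tertiary alcohol by TBSOTf masks it for the organometallic, base and carbenoid steps; no stereocentre is touched.

**Step 2**
Reactants: 2
Product: 3, (3S)-3-(TBSO)-3-isopropyl-6-oxoheptanal
Conditions: O3, CH2Cl2/MeOH, −78 °C; then Me2S
Reagents that add atoms: ozone, O=[O+][O-] (supplies the two carbonyl oxygens)
Why: Ozonolysis cleaves the only alkene, the trisubstituted ring alkene, and opens the ring to the keto-aldehyde with the carbinol stereocentre unchanged.

**Step 3**
Reactants: 3
Product: 4, (5R)-5-(TBSO)-2-methyl-5-isopropylcyclopent-1-ene-1-carbaldehyde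
Conditions: pyrrolidine (20 mol %), AcOH, benzene, 50 °C
Reagents that add atoms: none
Why: This is an intramolecular aldol condensation. The aldehyde enamine attacks the methyl ketone in a 5-(enolendo)-exo closure, and dehydration gives the conjugated tetrasubstituted enal. The ring is the future five-membered ring and the silyloxy carbon is untouched.

**Step 4**
Reactants: 4
Product: 5, 1-[(5R)-5-(TBSO)-2-methyl-5-isopropylcyclopent-1-en-1-yl]ethan-1-ol (carbinol epimers)
Conditions: MeMgBr, THF, −78 → 0 °C
Reagents that add atoms: MeMgBr, C[Mg]Br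
Why: Grignard 1,2-addition to the enal. The new carbinol centre is irrelevant because it is oxidised in the next step.

**Step 5**
Reactants: 5
Product: 6, the methyl ketone 1-[(5R)-5-(TBSO)-2-methyl-5-isopropylcyclopent-1-en-1-yl]ethan-1-one
Conditions: activated MnO2, CH2Cl2, rt
Reagents that add atoms: none
Why: MnO2 oxidises the allylic alcohol chemoselectively (allylic oxidation) and removes the epimer mixture.

**Step 6**
Reactants: 6
Product: 7, the 2-siloxydiene (TMS enol ether of 6)
Conditions: LDA, THF, −78 °C; then TMSCl, Et3N
Reagents that add atoms: TMSCl, C[Si](C)(C)Cl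
Why: The only α-hydrogens on the carbonyl side are those of the acetyl CH3, so kinetic enolisation and O-silylation give the terminal silyl enol ether CH2=C(OTMS)–C=C without regiochemical ambiguity.

**Step 7**
Reactants: 8, methyl vinyl ketone; 9, p-toluenesulfonyl hydrazide
Product: 10, MVK tosylhydrazone
Conditions: MeOH, rt
Reagents that add atoms: none
Why: Hydrazone condensation gives the bench-stable precursor of the CH2=CH–C(:)–CH3 vinylcarbene, the C4 unit (future C(Me)=CH–CH2).

**Step 8**
Reactants: 7; 10
Product: 11, the bicyclic TMS enol ether (cyclohepta-1,4-diene fused to the cyclopentane)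
Conditions: NaH, then Rh2(OAc)4 (2 mol %), BnEt3N⁺Cl⁻ (10 mol %), dioxane, 40 °C; then 80 °C
Reagents that add atoms: 10, C=CC(C)=NNS(=O)(=O)c1ccc(C)cc1, which contributes a C4H5 unit (NaH is only a base)
Why: This is a formal [4+3] annulation. Slow Bamford–Stevens diazoalkene generation feeds a Rh-vinylcarbenoid, which cyclopropanates the electron-rich CH2=C(OTMS) alkene selectively. The resulting cis-siloxy-divinylcyclopropane undergoes a boat Cope rearrangement that forms the C3–C4 bond. The quaternary C(Me) is created on the cyclopentene face anti to the allylic C–O bond of the OTBS carbon, so the new ring bond is cis to iPr. The alkenes end up as T1=T2 (the C6=C7 ring alkene) and the TMS enol ether.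

**Step 9**
Reactants: 11
Product: 12, the trans-fused 4-ketone with C3-OTBS, C3-iPr and 8a-Me
Conditions: 1 M HCl, THF, 0 °C, 10 min
Reagents that add atoms: none
Why: Mild enol-ether hydrolysis. Kinetic protonation at C3a occurs anti to the axial angular methyl, giving the trans ring fusion.

**Step 10**
Reactants: 12
Product: 13, the C4 alcohol epimeric to the target (OH syn to the angular Me)
Conditions: L-Selectride, THF, −78 °C
Reagents that add atoms: none (hydride only)
Why: Substrate-controlled reduction. Hydride approaches anti to the angular methyl, which blocks the 1,3-related face, so the OH ends up trans to H-3a, the inverted configuration.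

**Step 11**
Reactants: 13; 14, 4-(TBSO)benzoic acid
Product: 15, the TBS-protected ferutinine
Conditions: DIAD, PPh3, THF, 0 °C → rt
Reagents that add atoms: 14, CC(C)(C)[Si](C)(C)Oc1ccc(cc1)C(=O)O (acyl donor; DIAD/PPh3 are not incorporated)
Why: Mitsunobu esterification proceeds with SN2 inversion at the secondary carbinol, giving the required C4 configuration and installing the ester in one step.

**Step 12**
Reactants: 15
Product: 16, ferutinine
Conditions: HF·pyridine, pyridine/THF, 0 °C → 40 °C
Reagents that add atoms: none
Why: Acidic fluoride removes both the aryl and the tertiary alkyl TBS ethers without basic acyl migration or β-elimination. The aryl ester and the C6=C7 alkene survive.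

## Compound list
1 | (S)-terpinen-4-ol | CC1=CC[C@](O)(C(C)C)CC1 | starting material
2 | (S)-TBS ether of 1 | CC1=CC[C@](O[Si](C)(C)C(C)(C)C)(C(C)C)CC1 | intermediate
3 | (3S)-3-(TBSO)-3-isopropyl-6-oxoheptanal | CC(=O)CC[C@@](O[Si](C)(C)C(C)(C)C)(C(C)C)CC=O | intermediate
4 | (5R)-5-(TBSO)-2-methyl-5-isopropylcyclopent-1-ene-1-carbaldehyde | CC1=C(C=O)[C@](O[Si](C)(C)C(C)(C)C)(C(C)C)CC1 | intermediate
5 | 1-[(5R)-5-(TBSO)-2-methyl-5-isopropylcyclopent-1-en-1-yl]ethanol, carbinol epimers | CC1=C(C(C)O)[C@](O[Si](C)(C)C(C)(C)C)(C(C)C)CC1 | intermediate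
6 | 1-[(5R)-5-(TBSO)-2-methyl-5-isopropylcyclopent-1-en-1-yl]ethanone | CC1=C(C(C)=O)[C@](O[Si](C)(C)C(C)(C)C)(C(C)C)CC1 | intermediate
7 | 2-siloxydiene (TMS enol ether of 6) | C=C(O[Si](C)(C)C)C1=C(C)CC[C@@]1(O[Si](C)(C)C(C)(C)C)C(C)C | intermediate
8 | methyl vinyl ketone | C=CC(C)=O | starting material
9 | p-toluenesulfonyl hydrazide | Cc1ccc(cc1)S(=O)(=O)NN | starting material
10 | MVK tosylhydrazone | C=CC(C)=NNS(=O)(=O)c1ccc(C)cc1 | intermediate
11 | bicyclic TMS enol ether (3-OTBS-3-iPr-6,8a-dimethyl-octahydroazulene, 3a=4 enol ether) | CC1=CC[C@@]2(C)CC[C@@](O[Si](C)(C)C(C)(C)C)(C(C)C)C2=C(O[Si](C)(C)C)C1 | intermediate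
12 | trans-fused 4-ketone | CC1=CC[C@@]2(C)CC[C@@](O[Si](C)(C)C(C)(C)C)(C(C)C)[C@@H]2C(=O)C1 | intermediate
13 | 4-epi alcohol (OH syn to 8a-Me) | CC1=CC[C@@]2(C)CC[C@@](O[Si](C)(C)C(C)(C)C)(C(C)C)[C@@H]2[C@H](O)C1 | intermediate
14 | 4-(TBSO)benzoic acid | CC(C)(C)[Si](C)(C)Oc1ccc(cc1)C(=O)O | starting material
15 | bis-TBS ferutinine | CC1=CC[C@@]2(C)CC[C@@](O[Si](C)(C)C(C)(C)C)(C(C)C)[C@@H]2[C@@H](OC(=O)c2ccc(O[Si](C)(C)C(C)(C)C)cc2)C1 | intermediate
16 | ferutinine | CC1=CC[C@@]2(C)CC[C@@](O)(C(C)C)[C@@H]2[C@@H](OC(=O)c2ccc(O)cc2)C1 | target

## Totals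
Total steps: 12. Longest linear sequence: 11 (Steps 1–6 and 8–12; Step 7 is a parallel preparation of reagent 10).

## Three steps most likely to fail
1. **Step 8 (vinylcarbene [4+3] and Cope).** The unstabilised vinyldiazoalkane may cyclise to a pyrazole, and the Cope closure at a fully substituted terminus may be slow or give the wrong face at the quaternary centre. Fallback: reduce the enal 4 to the allylic alcohol, install the quaternary centre by Johnson–Claisen rearrangement, and close the seven-membered ring by ring-closing metathesis.
2. **Step 3 (regioselective aldol condensation).** The enamine may close through the ketone instead, giving the acetylcyclopentene, or the β-siloxy aldehyde may eliminate. Fallback: form the aldehyde silyl enol ether and cyclise it by a TiCl4-mediated Mukaiyama aldol followed by dehydration, which changes the mechanism from enamine to Lewis-acid enol silane.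
3. **Steps 10–11 (C4 configuration).** Hydride facial selectivity or the hindered Mitsunobu inversion may fail through the wrong epimer or elimination. Fallback: remove the tertiary silyl group and reduce the ketone with a hydroxyl-directed reagent (Me4NBH(OAc)3), whose delivery is controlled by the tertiary OH, then acylate with Steglich esterification.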